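**Plan**

1. Retrosynthesis: remove the two galloyl esters (lower O3 and ring B O3′), cut C4–C4a of the lower ring C (epoxide–arene closure), then the lower O1–C2 aryl ether (Mitsunobu), then the interflavan C4(upper)–C6(lower) bond, then the upper ring C in the same two ways.
2. Forward: the upper ring C is closed first, C4 is oxidised and joined to a phloroglucinol triether, the freed para phenol is etherified with the ring B epoxy alcohol, the lower ring C is closed, then esterification and global hydrogenolysis follow.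
3. Enabling feature: before its ring C exists, the lower ring A is a 2-substituted phloroglucinol with O1 para to C6. C4a and C8, the two carbons ortho to O1, are interchanged by rotation about the C4(upper)–C6 bond, so closing C4–C4a at either one gives only the 4→6 dimer.
4. Stereochemistry: a Sharpless kinetic-resolution epoxidation sets the carbinol and oxirane carbons of each unit; Mitsunobu inversion turns erythro into threo, which becomes 2,3-cis (2R,3R); the 4β bond forms trans to the upper 3-O substituent.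

Key step: step 15

Assumption: 1, 2, 5, 13, 21 and all reagents are taken as commercial; the CIP descriptor of upper C4 is S in 11, 12, 18 and 24 but R in 19, 20, 22 and 23, although the 4β geometry never changes, because the ranking of its two aryl neighbours depends on the substituents of the lower ring A.

**Route**

Step 1
Reactants: 1 4-(benzyloxy)benzaldehyde; 2 vinylmagnesium bromide
Product: 3 rac-1-[4-(benzyloxy)phenyl]prop-2-en-1-ol
Conditions: 2 (1.2 equiv), THF, −78 → 0 °C; aq. NH4Cl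
Reagents that add atoms: none
Why: Grignard 1,2-addition to an aromatic aldehyde gives the racemic aryl vinyl carbinol that step 2 resolves.

Step 2
Reactants: 3 rac-1-[4-(benzyloxy)phenyl]prop-2-en-1-ol
Product: 4 (S)-[4-(benzyloxy)phenyl][(2R)-oxiran-2-yl]methanol (erythro)
Conditions: Ti(OiPr)4 (0.2 equiv), L-(+)-diisopropyl tartrate (0.3 equiv), t-BuOOH (0.45 equiv), 4 Å MS, CH2Cl2, −20 °C
Reagents that add atoms: tert-butyl hydroperoxide, CC(C)(C)OO
Why: Sharpless kinetic resolution by asymmetric epoxidation, in which the L-(+)-tartrate complex epoxidises the (R)-carbinol fast and erythro-selectively and so sets both the carbinol centre (S after the priority change) and the oxirane centre (R), while the substoichiometric oxidant leaves the slow (S)-enantiomer of 3 behind for chromatographic removal.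

Step 3
Reactants: 4 (S)-[4-(benzyloxy)phenyl][(2R)-oxiran-2-yl]methanol; 5 3,5-bis(benzyloxy)phenol
Product: 6 (2R)-2-{(R)-[4-(benzyloxy)phenyl][3,5-bis(benzyloxy)phenoxy]methyl}oxirane (threo)
Conditions: PPh3 (1.5 equiv), DIAD (1.5 equiv), toluene, 0 °C → rt
Reagents that add atoms: none
Why: Mitsunobu etherification, in which the phenoxide displaces the activated benzylic oxygen with SN2 inversion (S → R) and so converts the erythro epoxy alcohol into the threo aryloxy epoxide needed for a 2,3-cis flavan, the oxirane staying intact.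

Step 4
Reactants: 6 (2R)-2-{(R)-[4-(benzyloxy)phenyl][3,5-bis(benzyloxy)phenoxy]methyl}oxirane
Product: 7 (2R,3R)-5,7-bis(benzyloxy)-2-[4-(benzyloxy)phenyl]chroman-3-ol (5,7,4′-tri-O-benzyl-(−)-epiafzelechin)
Conditions: BF3·OEt2 (1.1 equiv), CH2Cl2, −78 → −40 °C
Reagents that add atoms: none
Why: intramolecular Friedel–Crafts epoxide–arene cyclization (6-endo at the unsubstituted oxirane carbon) closes ring C through C4–C4a at either of the two identical ortho carbons of the symmetric ring, with C2 and C3 carried over unchanged from 6.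

Step 5
Reactants: 7 (2R,3R)-5,7-bis(benzyloxy)-2-[4-(benzyloxy)phenyl]chroman-3-ol
Product: 8 (2R,3R,4S)-5,7-bis(benzyloxy)-2-[4-(benzyloxy)phenyl]-4-(2-ethoxyethoxy)chroman-3-ol (4β ether)
Conditions: DDQ (2 equiv), 2-ethoxyethanol (5 equiv), CH2Cl2, rt
Reagents that add atoms: 2-ethoxyethanol, CCOCCO
Why: DDQ abstracts hydride from C4, which is benzylic to the dioxygenated ring A, and the cation is trapped by the alcohol trans to the 3-hydroxyl, a known C4 activation of benzylated flavan-3-ols that should give the 4β ether.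

Step 6
Reactants: 8 (2R,3R,4S)-5,7-bis(benzyloxy)-2-[4-(benzyloxy)phenyl]-4-(2-ethoxyethoxy)chroman-3-ol
Product: 9 (2R,3R,4S)-3,5,7-tris(benzyloxy)-2-[4-(benzyloxy)phenyl]-4-(2-ethoxyethoxy)chromane
Conditions: NaH (1.5 equiv), BnBr (1.5 equiv), Bu4NI (cat.), DMF, 0 °C → rt
Reagents that add atoms: benzyl bromide, BrCc1ccccc1
Why: Williamson benzylation of the only hydroxyl masks the upper O3 with a group that falls in the final hydrogenolysis and keeps it distinct from the lower 3-OH set free in step 15.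

Step 7
Reactants: 5 3,5-bis(benzyloxy)phenol
Product: 10 [3,5-bis(benzyloxy)phenoxy]tri(propan-2-yl)silane
Conditions: TIPSCl (1.2 equiv), imidazole (2.5 equiv), DMF, rt
Reagents that add atoms: chlorotri(propan-2-yl)silane, CC(C)[Si](Cl)(C(C)C)C(C)C
Why: silylation of the phenol gives a bulky silyl ether that marks the future O1 of the lower unit and shields its two ortho carbons in step 8.

Step 8
Reactants: 9 (2R,3R,4S)-3,5,7-tris(benzyloxy)-2-[4-(benzyloxy)phenyl]-4-(2-ethoxyethoxy)chromane; 10 [3,5-bis(benzyloxy)phenoxy]tri(propan-2-yl)silane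
Product: 11 {3,5-bis(benzyloxy)-4-[(2R,3R,4S)-3,5,7-tris(benzyloxy)-2-[4-(benzyloxy)phenyl]chroman-4-yl]phenoxy}tri(propan-2-yl)silane
Conditions: 10 (3 equiv), TMSOTf (0.1 equiv), CH2Cl2, −78 °C; Et3N quench
Reagents that add atoms: none
Why: Lewis acid ionisation of the 4-alkoxy group gives the flavan-4-yl cation, which arylates 10 in a Friedel–Crafts step (the way the interflavan bond is thought to form in nature) at the carbon para to the silyl ether, whose two ortho carbons are blocked by the triisopropylsilyl group, and from the face trans to the 3-benzyloxy group (4β), with excess 10 suppressing self-condensation of 9.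

Step 9
Reactants: 11 {3,5-bis(benzyloxy)-4-[(2R,3R,4S)-3,5,7-tris(benzyloxy)-2-[4-(benzyloxy)phenyl]chroman-4-yl]phenoxy}tri(propan-2-yl)silane
Product: 12 3,5-bis(benzyloxy)-4-[(2R,3R,4S)-3,5,7-tris(benzyloxy)-2-[4-(benzyloxy)phenyl]chroman-4-yl]phenol
Conditions: Bu4NF (1.2 equiv), AcOH (1.2 equiv), THF, 0 °C
Reagents that add atoms: none
Why: buffered fluoride cleaves the aryl silyl ether selectively and frees the one phenol para to the upper unit, leaving the benzyl ethers untouched.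

Step 10
Reactants: 13 3,4,5-trihydroxybenzaldehyde
Product: 14 7-hydroxy-2,2-diphenyl-1,3-benzodioxole-5-carbaldehyde
Conditions: Ph2CCl2 (1.1 equiv), K2CO3 (2.5 equiv), MeCN, rt, argon
Reagents that add atoms: dichlorodiphenylmethane, ClC(Cl)(c1ccccc1)c1ccccc1
Why: ketal formation across two adjacent phenols of the symmetric triol leaves exactly one hydroxyl free, which differentiates the future O3′ from O4′ and O5′ with a group that is hydrogenolysed at the end.

Step 11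
Reactants: 14 7-hydroxy-2,2-diphenyl-1,3-benzodioxole-5-carbaldehyde
Product: 15 7-{[tert-butyl(dimethyl)silyl]oxy}-2,2-diphenyl-1,3-benzodioxole-5-carbaldehyde
Conditions: TBSCl (1.2 equiv), imidazole (2.5 equiv), DMF, rt
Reagents that add atoms: tert-butyl(chloro)dimethylsilane, CC(C)(C)[Si](C)(C)Cl
Why: silylation protects the remaining phenol with a group orthogonal to benzyl ethers and to the ketal, so that O3′ can be unmasked alone in step 16.

Step 12
Reactants: 15 7-{[tert-butyl(dimethyl)silyl]oxy}-2,2-diphenyl-1,3-benzodioxole-5-carbaldehyde; 2 vinylmagnesium bromide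
Product: 16 rac-1-(7-{[tert-butyl(dimethyl)silyl]oxy}-2,2-diphenyl-1,3-benzodioxol-5-yl)prop-2-en-1-ol
Conditions: 2 (1.2 equiv), THF, −78 → 0 °C; aq. NH4Cl
Reagents that add atoms: none
Why: Grignard 1,2-addition to the aldehyde gives the racemic aryl vinyl carbinol, the aryl silyl ether and the ketal being inert to the reagent.

Step 13
Reactants: 16 rac-1-(7-{[tert-butyl(dimethyl)silyl]oxy}-2,2-diphenyl-1,3-benzodioxol-5-yl)prop-2-en-1-ol
Product: 17 (S)-(7-{[tert-butyl(dimethyl)silyl]oxy}-2,2-diphenyl-1,3-benzodioxol-5-yl)[(2R)-oxiran-2-yl]methanol (erythro)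
Conditions: Ti(OiPr)4 (0.2 equiv), L-(+)-diisopropyl tartrate (0.3 equiv), t-BuOOH (0.45 equiv), 4 Å MS, CH2Cl2, −20 °C
Reagents that add atoms: tert-butyl hydroperoxide, CC(C)(C)OO
Why: Sharpless kinetic resolution as in step 2, the L-(+)-tartrate complex setting the carbinol (S) and oxirane (R) centres of the fast-reacting enantiomer while the slow enantiomer of 16 stays behind.

Step 14
Reactants: 12 3,5-bis(benzyloxy)-4-[(2R,3R,4S)-3,5,7-tris(benzyloxy)-2-[4-(benzyloxy)phenyl]chroman-4-yl]phenol; 17 (S)-(7-{[tert-butyl(dimethyl)silyl]oxy}-2,2-diphenyl-1,3-benzodioxol-5-yl)[(2R)-oxiran-2-yl]methanol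
Product: 18 (2R,3R,4S)-3,5,7-tris(benzyloxy)-2-[4-(benzyloxy)phenyl]-4-{2,6-bis(benzyloxy)-4-[(R)-(7-{[tert-butyl(dimethyl)silyl]oxy}-2,2-diphenyl-1,3-benzodioxol-5-yl)[(2R)-oxiran-2-yl]methoxy]phenyl}chromane
Conditions: 17 (1.3 equiv), PPh3 (1.5 equiv), DIAD (1.5 equiv), toluene, 0 °C → rt
Reagents that add atoms: none
Why: Mitsunobu etherification of the unhindered para phenol with SN2 inversion at the benzylic carbinol (S → R) gives the threo aryloxy epoxide, and any diastereomer arising from the minor enantiomer of 17 can be removed here by chromatography.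

Step 15
Reactants: 18 (2R,3R,4S)-3,5,7-tris(benzyloxy)-2-[4-(benzyloxy)phenyl]-4-{2,6-bis(benzyloxy)-4-[(R)-(7-{[tert-butyl(dimethyl)silyl]oxy}-2,2-diphenyl-1,3-benzodioxol-5-yl)[(2R)-oxiran-2-yl]methoxy]phenyl}chromane
Product: 19 (2R,3R)-5,7-bis(benzyloxy)-2-(7-{[tert-butyl(dimethyl)silyl]oxy}-2,2-diphenyl-1,3-benzodioxol-5-yl)-6-[(2R,3R,4R)-3,5,7-tris(benzyloxy)-2-[4-(benzyloxy)phenyl]chroman-4-yl]chroman-3-ol
Conditions: BF3·OEt2 (1.1 equiv), CH2Cl2, −78 → −40 °C; aq. NaHCO3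
Reagents that add atoms: none
Why: BF3 coordinates the oxirane oxygen and the phloroglucinol-type ring of 18 attacks the unsubstituted oxirane carbon from the rear through one of its two carbons ortho to the ether oxygen (each is ortho or para to all three ring oxygens), giving a Wheland intermediate that rearomatises by proton loss, so the strain of the three-membered ring pays for the new C4–C4a bond. The closest known reaction type is the intramolecular Friedel–Crafts epoxide–arene cyclization of aryl glycidyl ethers to chroman-3-ols under Lewis acid or gold catalysis. Ring C of the lower unit closes in the 6-endo-tet mode, whereas the 5-exo mode at the internal oxirane carbon would give a dihydrobenzofuran and is disfavoured because that carbon is hindered and inductively deactivated by the neighbouring aryloxy-bearing carbon. No new stereocentre is formed: lower C2 and C3 are the benzylic ether carbon and the untouched oxirane carbon of 18, whose threo relation (resolution in step 13, inversion in step 14) becomes 2,3-cis. The position of closure needs no control, because the two ortho carbons are interchanged by rotation about the C4(upper)–aryl bond and either closure places the upper unit at C6. The step does need chemoselectivity over ionisation of the benzylic aryl ether and over 5-endo attack by ring B, which should be secured at low temperature because the para oxygen of ring B is an acetal oxygen and ring B is far less nucleophilic than the tri-oxygenated ring A.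

Step 16
Reactants: 19 (2R,3R)-5,7-bis(benzyloxy)-2-(7-{[tert-butyl(dimethyl)silyl]oxy}-2,2-diphenyl-1,3-benzodioxol-5-yl)-6-[(2R,3R,4R)-3,5,7-tris(benzyloxy)-2-[4-(benzyloxy)phenyl]chroman-4-yl]chroman-3-ol
Product: 20 6-{(2R,3R)-5,7-bis(benzyloxy)-3-hydroxy-6-[(2R,3R,4R)-3,5,7-tris(benzyloxy)-2-[4-(benzyloxy)phenyl]chroman-4-yl]chroman-2-yl}-2,2-diphenyl-1,3-benzodioxol-4-ol
Conditions: Bu4NF (1.2 equiv), AcOH (1.2 equiv), THF, 0 °C
Reagents that add atoms: none
Why: buffered fluoride removes the aryl silyl ether only, so that exactly the two oxygens to be galloylated (lower O3 and ring B O3′) are free.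

Step 17
Reactants: 20 6-{(2R,3R)-5,7-bis(benzyloxy)-3-hydroxy-6-[(2R,3R,4R)-3,5,7-tris(benzyloxy)-2-[4-(benzyloxy)phenyl]chroman-4-yl]chroman-2-yl}-2,2-diphenyl-1,3-benzodioxol-4-ol; 21 3,4,5-tris(benzyloxy)benzoic acid
Product: 23 (2R,3R)-5,7-bis(benzyloxy)-2-(2,2-diphenyl-7-{[3,4,5-tris(benzyloxy)benzoyl]oxy}-1,3-benzodioxol-5-yl)-6-[(2R,3R,4R)-3,5,7-tris(benzyloxy)-2-[4-(benzyloxy)phenyl]chroman-4-yl]chroman-3-yl 3,4,5-tris(benzyloxy)benzoate, via phenolic monoester 22 (not isolated)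
Conditions: 21 (3 equiv), DCC (3 equiv), DMAP (0.5 equiv), CH2Cl2, rt
Reagents that add atoms: none
Why: Steglich esterification acylates the phenol first and then the hindered axial 3-hydroxyl, as is established for 3-O-galloylation of benzylated epi-series flavan-3-ols, and no other hydroxyl is free.

Step 18
Reactants: 23 (2R,3R)-5,7-bis(benzyloxy)-2-(2,2-diphenyl-7-{[3,4,5-tris(benzyloxy)benzoyl]oxy}-1,3-benzodioxol-5-yl)-6-[(2R,3R,4R)-3,5,7-tris(benzyloxy)-2-[4-(benzyloxy)phenyl]chroman-4-yl]chroman-3-yl 3,4,5-tris(benzyloxy)benzoate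
Product: 24 (2R,3R)-2-{3,4-dihydroxy-5-[(3,4,5-trihydroxybenzoyl)oxy]phenyl}-5,7-dihydroxy-6-[(2R,3R,4S)-3,5,7-trihydroxy-2-(4-hydroxyphenyl)chroman-4-yl]chroman-3-yl 3,4,5-trihydroxybenzoate (CNP0290965.1)
Conditions: H2 (1 atm), Pd(OH)2/C, THF–MeOH (1:1), rt, neutral work-up, short contact time
Reagents that add atoms: none
Why: catalytic hydrogenolysis cleaves the twelve benzyl ethers and the diphenylmethylene ketal in one operation under neutral conditions that should spare both esters and avoid acyl migration on the pyrogallol ring.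

**Compound list**

1 | 4-(benzyloxy)benzaldehyde | O=Cc1ccc(OCc2ccccc2)cc1 | starting material
2 | vinylmagnesium bromide | C=C[Mg]Br | starting material
3 | rac-1-[4-(benzyloxy)phenyl]prop-2-en-1-ol | C=CC(O)c1ccc(OCc2ccccc2)cc1 | intermediate
4 | (S)-[4-(benzyloxy)phenyl][(2R)-oxiran-2-yl]methanol | O[C@@H](c1ccc(OCc2ccccc2)cc1)[C@H]1CO1 | intermediate
5 | 3,5-bis(benzyloxy)phenol | Oc1cc(OCc2ccccc2)cc(OCc2ccccc2)c1 | starting material
6 | (2R)-2-{(R)-[4-(benzyloxy)phenyl][3,5-bis(benzyloxy)phenoxy]methyl}oxirane | C(Oc1cc(OCc2ccccc2)cc(O[C@H](c2ccc(OCc3ccccc3)cc2)[C@H]2CO2)c1)c1ccccc1 | intermediate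
7 | (2R,3R)-5,7-bis(benzyloxy)-2-[4-(benzyloxy)phenyl]chroman-3-ol | O[C@@H]1Cc2c(OCc3ccccc3)cc(OCc3ccccc3)cc2O[C@@H]1c1ccc(OCc2ccccc2)cc1 | intermediate
8 | (2R,3R,4S)-5,7-bis(benzyloxy)-2-[4-(benzyloxy)phenyl]-4-(2-ethoxyethoxy)chroman-3-ol | O[C@@H]1[C@@H](OCCOCC)c2c(OCc3ccccc3)cc(OCc3ccccc3)cc2O[C@@H]1c1ccc(OCc2ccccc2)cc1 | intermediate
9 | (2R,3R,4S)-3,5,7-tris(benzyloxy)-2-[4-(benzyloxy)phenyl]-4-(2-ethoxyethoxy)chromane | C(O[C@@H]1[C@@H](OCCOCC)c2c(OCc3ccccc3)cc(OCc3ccccc3)cc2O[C@@H]1c1ccc(OCc2ccccc2)cc1)c1ccccc1 | intermediate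
10 | [3,5-bis(benzyloxy)phenoxy]tri(propan-2-yl)silane | CC(C)[Si](Oc1cc(OCc2ccccc2)cc(OCc2ccccc2)c1)(C(C)C)C(C)C | intermediate
11 | {3,5-bis(benzyloxy)-4-[(2R,3R,4S)-3,5,7-tris(benzyloxy)-2-[4-(benzyloxy)phenyl]chroman-4-yl]phenoxy}tri(propan-2-yl)silane | CC(C)[Si](Oc1cc(OCc2ccccc2)c([C@H]2c3c(OCc4ccccc4)cc(OCc4ccccc4)cc3O[C@H](c3ccc(OCc4ccccc4)cc3)[C@@H]2OCc2ccccc2)c(OCc2ccccc2)c1)(C(C)C)C(C)C | intermediate
12 | 3,5-bis(benzyloxy)-4-[(2R,3R,4S)-3,5,7-tris(benzyloxy)-2-[4-(benzyloxy)phenyl]chroman-4-yl]phenol | Oc1cc(OCc2ccccc2)c([C@H]2c3c(OCc4ccccc4)cc(OCc4ccccc4)cc3O[C@H](c3ccc(OCc4ccccc4)cc3)[C@@H]2OCc2ccccc2)c(OCc2ccccc2)c1 | intermediate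
13 | 3,4,5-trihydroxybenzaldehyde | O=Cc1cc(O)c(O)c(O)c1 | starting material
14 | 7-hydroxy-2,2-diphenyl-1,3-benzodioxole-5-carbaldehyde | O=Cc1cc(O)c2OC(c3ccccc3)(c3ccccc3)Oc2c1 | intermediate
15 | 7-{[tert-butyl(dimethyl)silyl]oxy}-2,2-diphenyl-1,3-benzodioxole-5-carbaldehyde | O=Cc1cc(O[Si](C)(C)C(C)(C)C)c2OC(c3ccccc3)(c3ccccc3)Oc2c1 | intermediate
16 | rac-1-(7-{[tert-butyl(dimethyl)silyl]oxy}-2,2-diphenyl-1,3-benzodioxol-5-yl)prop-2-en-1-ol | C=CC(O)c1cc(O[Si](C)(C)C(C)(C)C)c2OC(c3ccccc3)(c3ccccc3)Oc2c1 | intermediate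
17 | (S)-(7-{[tert-butyl(dimethyl)silyl]oxy}-2,2-diphenyl-1,3-benzodioxol-5-yl)[(2R)-oxiran-2-yl]methanol | O[C@@H](c1cc(O[Si](C)(C)C(C)(C)C)c2OC(c3ccccc3)(c3ccccc3)Oc2c1)[C@H]1CO1 | intermediate
18 | (2R,3R,4S)-3,5,7-tris(benzyloxy)-2-[4-(benzyloxy)phenyl]-4-{2,6-bis(benzyloxy)-4-[(R)-(7-{[tert-butyl(dimethyl)silyl]oxy}-2,2-diphenyl-1,3-benzodioxol-5-yl)[(2R)-oxiran-2-yl]methoxy]phenyl}chromane | C(Oc1cc(O[C@H](c2cc(O[Si](C)(C)C(C)(C)C)c3OC(c4ccccc4)(c4ccccc4)Oc3c2)[C@H]2CO2)cc(OCc2ccccc2)c1[C@H]1c2c(OCc3ccccc3)cc(OCc3ccccc3)cc2O[C@H](c2ccc(OCc3ccccc3)cc2)[C@@H]1OCc1ccccc1)c1ccccc1 | intermediate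
19 | (2R,3R)-5,7-bis(benzyloxy)-2-(7-{[tert-butyl(dimethyl)silyl]oxy}-2,2-diphenyl-1,3-benzodioxol-5-yl)-6-[(2R,3R,4R)-3,5,7-tris(benzyloxy)-2-[4-(benzyloxy)phenyl]chroman-4-yl]chroman-3-ol | CC(C)(C)[Si](C)(C)Oc1cc([C@H]2Oc3cc(OCc4ccccc4)c([C@H]4c5c(OCc6ccccc6)cc(OCc6ccccc6)cc5O[C@H](c5ccc(OCc6ccccc6)cc5)[C@@H]4OCc4ccccc4)c(OCc4ccccc4)c3C[C@H]2O)cc2OC(c3ccccc3)(c3ccccc3)Oc12 | intermediate
20 | 6-{(2R,3R)-5,7-bis(benzyloxy)-3-hydroxy-6-[(2R,3R,4R)-3,5,7-tris(benzyloxy)-2-[4-(benzyloxy)phenyl]chroman-4-yl]chroman-2-yl}-2,2-diphenyl-1,3-benzodioxol-4-ol | Oc1cc([C@H]2Oc3cc(OCc4ccccc4)c([C@H]4c5c(OCc6ccccc6)cc(OCc6ccccc6)cc5O[C@H](c5ccc(OCc6ccccc6)cc5)[C@@H]4OCc4ccccc4)c(OCc4ccccc4)c3C[C@H]2O)cc2OC(c3ccccc3)(c3ccccc3)Oc12 | intermediate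
21 | 3,4,5-tris(benzyloxy)benzoic acid | OC(=O)c1cc(OCc2ccccc2)c(OCc2ccccc2)c(OCc2ccccc2)c1 | starting material
22 | 6-{(2R,3R)-5,7-bis(benzyloxy)-3-hydroxy-6-[(2R,3R,4R)-3,5,7-tris(benzyloxy)-2-[4-(benzyloxy)phenyl]chroman-4-yl]chroman-2-yl}-2,2-diphenyl-1,3-benzodioxol-4-yl 3,4,5-tris(benzyloxy)benzoate (formed in the flask in step 17) | O=C(Oc1cc([C@H]2Oc3cc(OCc4ccccc4)c([C@H]4c5c(OCc6ccccc6)cc(OCc6ccccc6)cc5O[C@H](c5ccc(OCc6ccccc6)cc5)[C@@H]4OCc4ccccc4)c(OCc4ccccc4)c3C[C@H]2O)cc2OC(c3ccccc3)(c3ccccc3)Oc12)c1cc(OCc2ccccc2)c(OCc2ccccc2)c(OCc2ccccc2)c1 | intermediate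
23 | (2R,3R)-5,7-bis(benzyloxy)-2-(2,2-diphenyl-7-{[3,4,5-tris(benzyloxy)benzoyl]oxy}-1,3-benzodioxol-5-yl)-6-[(2R,3R,4R)-3,5,7-tris(benzyloxy)-2-[4-(benzyloxy)phenyl]chroman-4-yl]chroman-3-yl 3,4,5-tris(benzyloxy)benzoate | O=C(Oc1cc([C@H]2Oc3cc(OCc4ccccc4)c([C@H]4c5c(OCc6ccccc6)cc(OCc6ccccc6)cc5O[C@H](c5ccc(OCc6ccccc6)cc5)[C@@H]4OCc4ccccc4)c(OCc4ccccc4)c3C[C@H]2OC(=O)c2cc(OCc3ccccc3)c(OCc3ccccc3)c(OCc3ccccc3)c2)cc2OC(c3ccccc3)(c3ccccc3)Oc12)c1cc(OCc2ccccc2)c(OCc2ccccc2)c(OCc2ccccc2)c1 | intermediate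
24 | (2R,3R)-2-{3,4-dihydroxy-5-[(3,4,5-trihydroxybenzoyl)oxy]phenyl}-5,7-dihydroxy-6-[(2R,3R,4S)-3,5,7-trihydroxy-2-(4-hydroxyphenyl)chroman-4-yl]chroman-3-yl 3,4,5-trihydroxybenzoate (epiafzelechin-(4β→6)-epigallocatechin 3,3′-di-O-gallate) | O=C(Oc1cc([C@H]2Oc3cc(O)c([C@H]4c5c(O)cc(O)cc5O[C@H](c5ccc(O)cc5)[C@@H]4O)c(O)c3C[C@H]2OC(=O)c2cc(O)c(O)c(O)c2)cc(O)c1O)c1cc(O)c(O)c(O)c1 | target

**Step count and risks**

Total steps: 18. Longest linear sequence: 13 (steps 1–6, 8, 9, 14–18).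

Step 15 (key step). What may go wrong: on the crowded dimer the Lewis acid may ionise the lower benzylic aryl ether or the interflavan bond, or ring B may close a five-membered carbocycle, faster than the 6-endo closure. Fallback, setting out from 5, 17 and 9 and coming back at 19: the ring closure is moved in front of the interflavan coupling, and regiocontrol passes from symmetry to a bromine block. Phenol 5 and epoxy alcohol 17 are joined under the Mitsunobu conditions of step 3 to the monomeric threo aryloxy epoxide F1, which is cyclised as in step 4 (BF3·OEt2, CH2Cl2, −78 °C) to the protected epigallocatechin-type chroman-3-ol F2. NBS (CH2Cl2, −78 → 0 °C) brominates the more reactive C8 to give the 8-bromo chroman-3-ol F3. TMSOTf-catalysed coupling with 9 (CH2Cl2, −78 °C, F3 in excess) can then occur only at C6 and gives the 8-bromo dimer F4. Bromine–lithium exchange (n-BuLi, 2.2 equiv, THF, −78 °C; MeOH quench) removes the block and gives 19.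

Step 8. What may go wrong: poor positional selectivity of the arylation (attack at a carbon ortho instead of para to the silyl ether), or oligomerisation by self-condensation of the cation precursor. Fallback, setting out from 9 and coming back at 11: the cation is trapped with a symmetric nucleophile and the oxygens are differentiated afterwards by steric access. Compound 9 is coupled with benzene-1,3,5-triol (5 equiv, BF3·OEt2, THF–CH2Cl2, 0 °C), for which only one C-arylation product is possible, to give the flavan-4-yl phloroglucinol F5. TIPSCl (1.0 equiv, imidazole, DMF, 0 °C) should silylate the unhindered para hydroxyl rather than the two hydroxyls flanking the flavanyl group, giving the mono-silyl ether diol F6. Benzylation of the two remaining phenols (BnBr, K2CO3, DMF, rt) gives 11.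

Step 14. What may go wrong: loss of configuration at the benzylic carbon through an SN1 pathway, elimination, or slow displacement with the bulky phenol, all of which cost precious 12. Fallback, setting out from 15 and 12 and coming back at 18: the aryl ether is made by opening a cis epoxide instead of by displacing an activated alcohol. Aldehyde 15 is converted by a Still–Gennari olefination (methyl bis(2,2,2-trifluoroethyl)phosphonoacetate, KHMDS, 18-crown-6, THF, −78 °C) into the (Z)-enoate F7, which DIBAL-H (CH2Cl2, −78 °C) reduces to the (Z)-allylic alcohol F8. Sharpless epoxidation with the D-(−)-tartrate (Ti(OiPr)4, D-(−)-diisopropyl tartrate, t-BuOOH, CH2Cl2, −20 °C) gives the cis (2R,3S) epoxy alcohol F9. Phenol 12 opens F9 at the benzylic carbon with inversion (Ti(OiPr)4, toluene, 60 °C) to give the threo aryloxy diol F10. N-Tosylimidazole and NaH (THF, 0 °C) sulfonylate the primary hydroxyl to the primary tosylate F11, which closes in the same flask to the terminal epoxide 18 with retention at the secondary carbon.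

**Further compounds**

F1 | step 15 | (2R)-2-{(R)-[3,5-bis(benzyloxy)phenoxy](7-{[tert-butyl(dimethyl)silyl]oxy}-2,2-diphenyl-1,3-benzodioxol-5-yl)methyl}oxirane | C(Oc1cc(OCc2ccccc2)cc(O[C@H](c2cc(O[Si](C)(C)C(C)(C)C)c3OC(c4ccccc4)(c4ccccc4)Oc3c2)[C@H]2CO2)c1)c1ccccc1
F2 | step 15 | (2R,3R)-5,7-bis(benzyloxy)-2-(7-{[tert-butyl(dimethyl)silyl]oxy}-2,2-diphenyl-1,3-benzodioxol-5-yl)chroman-3-ol | O[C@@H]1Cc2c(OCc3ccccc3)cc(OCc3ccccc3)cc2O[C@@H]1c1cc(O[Si](C)(C)C(C)(C)C)c2OC(c3ccccc3)(c3ccccc3)Oc2c1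
F3 | step 15 | (2R,3R)-5,7-bis(benzyloxy)-8-bromo-2-(7-{[tert-butyl(dimethyl)silyl]oxy}-2,2-diphenyl-1,3-benzodioxol-5-yl)chroman-3-ol | O[C@@H]1Cc2c(OCc3ccccc3)cc(OCc3ccccc3)c(Br)c2O[C@@H]1c1cc(O[Si](C)(C)C(C)(C)C)c2OC(c3ccccc3)(c3ccccc3)Oc2c1
F4 | step 15 | (2R,3R)-5,7-bis(benzyloxy)-8-bromo-2-(7-{[tert-butyl(dimethyl)silyl]oxy}-2,2-diphenyl-1,3-benzodioxol-5-yl)-6-[(2R,3R,4R)-3,5,7-tris(benzyloxy)-2-[4-(benzyloxy)phenyl]chroman-4-yl]chroman-3-ol | CC(C)(C)[Si](C)(C)Oc1cc([C@H]2Oc3c(Br)c(OCc4ccccc4)c([C@H]4c5c(OCc6ccccc6)cc(OCc6ccccc6)cc5O[C@H](c5ccc(OCc6ccccc6)cc5)[C@@H]4OCc4ccccc4)c(OCc4ccccc4)c3C[C@H]2O)cc2OC(c3ccccc3)(c3ccccc3)Oc12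
F5 | step 8 | 2-[(2R,3R,4S)-3,5,7-tris(benzyloxy)-2-[4-(benzyloxy)phenyl]chroman-4-yl]benzene-1,3,5-triol | Oc1cc(O)c([C@H]2c3c(OCc4ccccc4)cc(OCc4ccccc4)cc3O[C@H](c3ccc(OCc4ccccc4)cc3)[C@@H]2OCc2ccccc2)c(O)c1
F6 | step 8 | 2-[(2R,3R,4S)-3,5,7-tris(benzyloxy)-2-[4-(benzyloxy)phenyl]chroman-4-yl]-5-{[tri(propan-2-yl)silyl]oxy}benzene-1,3-diol | CC(C)[Si](Oc1cc(O)c([C@H]2c3c(OCc4ccccc4)cc(OCc4ccccc4)cc3O[C@H](c3ccc(OCc4ccccc4)cc3)[C@@H]2OCc2ccccc2)c(O)c1)(C(C)C)C(C)C
F7 | step 14 | methyl (2Z)-3-(7-{[tert-butyl(dimethyl)silyl]oxy}-2,2-diphenyl-1,3-benzodioxol-5-yl)prop-2-enoate | COC(=O)/C=C\c1cc(O[Si](C)(C)C(C)(C)C)c2OC(c3ccccc3)(c3ccccc3)Oc2c1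
F8 | step 14 | (2Z)-3-(7-{[tert-butyl(dimethyl)silyl]oxy}-2,2-diphenyl-1,3-benzodioxol-5-yl)prop-2-en-1-ol | OC/C=C\c1cc(O[Si](C)(C)C(C)(C)C)c2OC(c3ccccc3)(c3ccccc3)Oc2c1
F9 | step 14 | [(2R,3S)-3-(7-{[tert-butyl(dimethyl)silyl]oxy}-2,2-diphenyl-1,3-benzodioxol-5-yl)oxiran-2-yl]methanol | OC[C@H]1O[C@H]1c1cc(O[Si](C)(C)C(C)(C)C)c2OC(c3ccccc3)(c3ccccc3)Oc2c1
F10 | step 14 | (2R,3R)-3-{3,5-bis(benzyloxy)-4-[(2R,3R,4S)-3,5,7-tris(benzyloxy)-2-[4-(benzyloxy)phenyl]chroman-4-yl]phenoxy}-3-(7-{[tert-butyl(dimethyl)silyl]oxy}-2,2-diphenyl-1,3-benzodioxol-5-yl)propane-1,2-diol | OC[C@@H](O)[C@H](Oc1cc(OCc2ccccc2)c([C@H]2c3c(OCc4ccccc4)cc(OCc4ccccc4)cc3O[C@H](c3ccc(OCc4ccccc4)cc3)[C@@H]2OCc2ccccc2)c(OCc2ccccc2)c1)c1cc(O[Si](C)(C)C(C)(C)C)c2OC(c3ccccc3)(c3ccccc3)Oc2c1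
F11 | step 14 | (2R,3R)-3-{3,5-bis(benzyloxy)-4-[(2R,3R,4S)-3,5,7-tris(benzyloxy)-2-[4-(benzyloxy)phenyl]chroman-4-yl]phenoxy}-3-(7-{[tert-butyl(dimethyl)silyl]oxy}-2,2-diphenyl-1,3-benzodioxol-5-yl)-2-hydroxypropyl 4-methylbenzenesulfonate | Cc1ccc(cc1)S(=O)(=O)OC[C@@H](O)[C@H](Oc1cc(OCc2ccccc2)c([C@H]2c3c(OCc4ccccc4)cc(OCc4ccccc4)cc3O[C@H](c3ccc(OCc4ccccc4)cc3)[C@@H]2OCc2ccccc2)c(OCc2ccccc2)c1)c1cc(O[Si](C)(C)C(C)(C)C)c2OC(c3ccccc3)(c3ccccc3)Oc2c1
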